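**Target:** (5R,8R,6'R)-5,8-epoxy-5,8-dihydro-β,ε-carotene (carotenoid numbering, ε end primed).

**Plan**
- Cuts: C11=C12 and C11'=C12' (two Wittig couplings to the C10 dialdehyde), C7'=C8' (Wittig on α-cyclocitral), C1'–C6' of ring ε (cation–allylsilane closure), O–C8 of the dihydrofuran (allene cyclisation) and C8–C9 (Sonogashira).
- Forward: an acyclic C10 chain with a tertiary methyl ether at C1' and a silicon-bearing stereocentre at C4' is closed to ring ε, then grown to the C15 phosphonium salt and the C25 aldehyde. The bicyclic furanoid C15 salt is made from β-cyclocitral and joined last.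
- Enabling feature: in ring ε the gem-dimethyl carbon C1' can carry a tertiary cation, C6' is the γ-carbon of a C4'-silyl allyl unit, and the ring double bond C4'=C5' lies exactly where that allylsilane leaves its alkene.
- Stereochemistry: C6' by 1,3-transfer from the C4' C–Si centre (sparteine-mediated lithiation). C5 by Sharpless epoxidation. C8 relayed from C5/C6 through an anti-SN2' hydride opening (centre to axis) and a gold-catalysed ring closure (axis to centre).

Key step: step 6

Remark: (Z)- and (E)-3-iodobut-2-en-1-ol are taken as purchased catalogue compounds (each is otherwise one or two known steps from but-2-yn-1-ol).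

**Route**

Step 1
Reactants: 1 4-methylpent-3-en-1-ol; 2 N,N-diisopropylcarbamoyl chloride
Product: 3 4-methylpent-3-en-1-yl N,N-diisopropylcarbamate
Conditions: Et3N, DMAP (cat.), CH2Cl2, reflux
Reagents that add atoms: none
Why: O-carbamoylation of the primary alcohol installs the directing group for the later α-lithiation.

Step 2
Reactants: 3 4-methylpent-3-en-1-yl N,N-diisopropylcarbamate
Product: 4 4-methoxy-4-methylpentyl N,N-diisopropylcarbamate
Conditions: MeOH (solvent), Amberlyst 15 (sulfonic acid resin, cat.), 50 °C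
Reagents that add atoms: methanol, CO
Why: Acid-catalysed Markovnikov hydroalkoxylation of the trisubstituted alkene stores the future C1' cation as a base-stable tertiary methyl ether.

Step 3
Reactants: 4 4-methoxy-4-methylpentyl N,N-diisopropylcarbamate; 5 2-[dimethyl(phenyl)silyl]-4,4,5,5-tetramethyl-1,3,2-dioxaborolane
Product: 8 2-[(1S)-1-[dimethyl(phenyl)silyl]-4-methoxy-4-methylpentyl]-4,4,5,5-tetramethyl-1,3,2-dioxaborolane, via lithiated carbamate 6 (not isolated), via silylborate complex 7 (not isolated)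
Conditions: s-BuLi, (+)-sparteine, Et2O, −78 °C, 5 h; then 5, −78 °C → reflux
Reagents that add atoms: none
Why: Sparteine-mediated enantioselective α-lithiation of the O-alkyl carbamate, borylation with retention and a Matteson-type 1,2-silyl shift with inversion should set the C4' C–Si centre, (+)-sparteine removing the pro-R hydrogen so that the (S)-boronate results.

Step 4
Reactants: 9 (2Z)-3-iodobut-2-en-1-ol
Product: 10 tert-butyl{[(2Z)-3-iodobut-2-en-1-yl]oxy}diphenylsilane
Conditions: TBDPSCl, imidazole, DMF, rt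
Reagents that add atoms: tert-butyl(chloro)diphenylsilane, CC(C)(C)[Si](Cl)(c1ccccc1)c1ccccc1
Why: Silylation gives an oxygen function that tolerates t-BuLi and is a poor leaving group towards TiCl4.

Step 5
Reactants: 8 2-[(1S)-1-[dimethyl(phenyl)silyl]-4-methoxy-4-methylpentyl]-4,4,5,5-tetramethyl-1,3,2-dioxaborolane; 10 tert-butyl{[(2Z)-3-iodobut-2-en-1-yl]oxy}diphenylsilane
Product: 14 tert-butyl{[(2E,4R)-4-[dimethyl(phenyl)silyl]-7-methoxy-3,7-dimethyloct-2-en-1-yl]oxy}diphenylsilane, via alkenyllithium 11 (not isolated), via alkenylborate complex 12 (not isolated), via iodoalkyl boronic ester 13 (not isolated)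
Conditions: 10, t-BuLi (2.0 equiv), Et2O, −78 °C; add 8 in THF, −78 → 0 °C; I2 (1.05 equiv), THF, −78 °C; NaOMe, MeOH, −78 °C → rt
Reagents that add atoms: none
Why: Zweifel olefination, in which the α-silylalkyl group migrates from boron to carbon with retention and the anti elimination of boron and iodine inverts the alkene geometry, so the alkenyllithium with the metal cis to CH2OSi should give the (E)-allylsilane with C4' intact.

Step 6
Reactants: 14 tert-butyl{[(2E,4R)-4-[dimethyl(phenyl)silyl]-7-methoxy-3,7-dimethyloct-2-en-1-yl]oxy}diphenylsilane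
Product: 15 tert-butyl(diphenyl){[(1R)-2,6,6-trimethylcyclohex-2-en-1-yl]methoxy}silane
Conditions: TiCl4 (1.2 equiv), 2,6-di-tert-butyl-4-methylpyridine (1.5 equiv), CH2Cl2 (0.01 M), −78 °C, 30 min; aq. NaHCO3
Reagents that add atoms: none
Why: Proposed new method: TiCl4 ionises the tertiary methyl ether to the C1' cation under proton-free conditions, the cation is captured by C6' (the γ-carbon of the allylsilane), and the β-silyl cation at C5' loses silicon to chloride, which places the double bond at C4'=C5' only; the closest known reaction types are the Hosomi–Sakurai tert-alkylation of allylsilanes by tertiary alkyl chlorides or ethers with TiCl4 and allylsilane-terminated cation–olefin cyclisations, neither shown for a simple tertiary cation with 1,3-chirality transfer into an α-cyclogeranyl ring. The six-membered ring closes in the 6-endo mode (all three allyl carbons inside the new ring) through a chair-like array. The new centre C6' is controlled by the C4' centre: the C–Si bond must lie anti-periplanar to the forming C1'–C6' bond (anti-SE2'), the tether carbon C3' then sits on the attacked face, and with the (E)-alkene this should give the (R) centre. The step needs ionisation at the tertiary ether and not at the allylic silyl ether (the more basic methoxy oxygen binds TiCl4 at low temperature), capture faster than proton loss from the cation (intramolecular, strongly nucleophilic allylsilane), and no protodesilylation (hindered pyridine as proton trap).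

Step 7
Reactants: 15 tert-butyl(diphenyl){[(1R)-2,6,6-trimethylcyclohex-2-en-1-yl]methoxy}silane
Product: 16 [(1R)-2,6,6-trimethylcyclohex-2-en-1-yl]methanol ((R)-α-cyclogeraniol)
Conditions: Bu4NF, THF, rt
Reagents that add atoms: none
Why: Fluoride cleavage of the silyl ether leaves the non-conjugated C6' centre untouched.

Step 8
Reactants: 16 [(1R)-2,6,6-trimethylcyclohex-2-en-1-yl]methanol; 17 1-(triphenyl-λ5-phosphanylidene)propan-2-one
Product: 19 (3E)-4-[(1R)-2,6,6-trimethylcyclohex-2-en-1-yl]but-3-en-2-one ((R)-α-ionone), via (R)-α-cyclocitral 18 (not isolated)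
Conditions: Dess–Martin periodinane, NaHCO3, CH2Cl2, 0 °C; then 17, 1,2-dichloroethane, 70 °C
Reagents that add atoms: none
Why: Buffered Dess–Martin oxidation and immediate Wittig reaction with the stabilised ylide should give the (E)-enone without isolating the epimerisable α-cyclocitral.

Step 9
Reactants: 19 (3E)-4-[(1R)-2,6,6-trimethylcyclohex-2-en-1-yl]but-3-en-2-one
Product: 20 (1E)-3-methyl-1-[(1R)-2,6,6-trimethylcyclohex-2-en-1-yl]penta-1,4-dien-3-ol (both C3 epimers)
Conditions: CH2=CHMgBr, THF, −20 → 0 °C; then H2O/aq. NH4Cl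
Reagents that add atoms: vinylmagnesium bromide, C=C[Mg]Br
Why: 1,2-Grignard addition to the methyl ketone, where the new carbinol centre is removed in the next step.

Step 10
Reactants: 20 (1E)-3-methyl-1-[(1R)-2,6,6-trimethylcyclohex-2-en-1-yl]penta-1,4-dien-3-ol
Product: 21 {(2E,4E)-3-methyl-5-[(1R)-2,6,6-trimethylcyclohex-2-en-1-yl]penta-2,4-dien-1-yl}triphenylphosphonium bromide
Conditions: Ph3P·HBr, MeOH, rt, 48 h
Reagents that add atoms: triphenylphosphonium bromide, [Br-].[PH+](c1ccccc1)(c1ccccc1)c1ccccc1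
Why: Ionisation of the tertiary bis-allylic alcohol and capture of the pentadienyl cation by triphenylphosphine at the terminal carbon is the classical route to C15 Wittig salts and is known to preserve the ε-ring centre.

Step 11
Reactants: 21 the C15 phosphonium bromide; 22 (2E,4E,6E)-2,7-dimethylocta-2,4,6-trienedial
Product: 24 (2E,4E,6E,8E,10E,12E)-2,7,11-trimethyl-13-[(1R)-2,6,6-trimethylcyclohex-2-en-1-yl]trideca-2,4,6,8,10,12-hexaenal, via phosphorus ylide 23 (not isolated)
Conditions: 22 (3 equiv), NaOMe, CH2Cl2/MeOH, 0 °C; then heptane, reflux (Z→E), crystallisation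
Reagents that add atoms: none
Why: Wittig mono-olefination of the excess dialdehyde forms C11'=C12', and the new double bond is equilibrated thermally to (E).

Step 12
Reactants: 25 2,6,6-trimethylcyclohex-1-ene-1-carbaldehyde (β-cyclocitral)
Product: 26 (2,6,6-trimethylcyclohex-1-en-1-yl)methanol
Conditions: NaBH4, MeOH, 0 °C
Reagents that add atoms: none
Why: Borohydride 1,2-reduction of the hindered enal gives the allylic alcohol needed for directed epoxidation.

Step 13
Reactants: 26 (2,6,6-trimethylcyclohex-1-en-1-yl)methanol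
Product: 27 [(1R,6R)-2,2,6-trimethyl-7-oxabicyclo[4.1.0]heptan-1-yl]methanol
Conditions: Ti(OiPr)4 (10 mol %), D-(−)-diethyl tartrate (12 mol %), t-BuOOH, 4 Å molecular sieves, CH2Cl2, −20 °C
Reagents that add atoms: tert-butyl hydroperoxide, CC(C)(C)OO
Why: Katsuki–Sharpless epoxidation of the tetrasubstituted allylic alcohol, where the D-(−)-tartrate should deliver oxygen to the face that makes C5 (R).

Step 14
Reactants: 27 [(1R,6R)-2,2,6-trimethyl-7-oxabicyclo[4.1.0]heptan-1-yl]methanol
Product: 28 (1S,6R)-2,2,6-trimethyl-7-oxabicyclo[4.1.0]heptane-1-carbaldehyde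
Conditions: Dess–Martin periodinane, NaHCO3, CH2Cl2, 0 °C → rt
Reagents that add atoms: none
Why: Buffered Dess–Martin oxidation gives the epoxy aldehyde, whose α-carbon is quaternary and cannot epimerise.

Step 15
Reactants: 28 (1S,6R)-2,2,6-trimethyl-7-oxabicyclo[4.1.0]heptane-1-carbaldehyde
Product: 29 (1R,6R)-1-ethynyl-2,2,6-trimethyl-7-oxabicyclo[4.1.0]heptane
Conditions: dimethyl (1-diazo-2-oxopropyl)phosphonate, K2CO3, MeOH, 0 °C → rt
Reagents that add atoms: dimethyl (1-diazo-2-oxopropyl)phosphonate, COP(=O)(OC)C(=[N+]=[N-])C(C)=O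
Why: Ohira–Bestmann (Seyferth–Gilbert) homologation converts the non-enolisable aldehyde into the terminal alkyne under mild base.

Step 16
Reactants: 29 (1R,6R)-1-ethynyl-2,2,6-trimethyl-7-oxabicyclo[4.1.0]heptane; 30 (2E)-3-iodobut-2-en-1-ol
Product: 31 (2E)-3-methyl-5-[(1R,6R)-2,2,6-trimethyl-7-oxabicyclo[4.1.0]heptan-1-yl]pent-2-en-4-yn-1-ol
Conditions: PdCl2(PPh3)2 (3 mol %), CuI (6 mol %), Et3N, THF, rt
Reagents that add atoms: none
Why: Sonogashira coupling forms C8–C9 with retention of the (E)-iodoalkene geometry and tolerates the free hydroxyl and the epoxide.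

Step 17
Reactants: 31 (2E)-3-methyl-5-[(1R,6R)-2,2,6-trimethyl-7-oxabicyclo[4.1.0]heptan-1-yl]pent-2-en-4-yn-1-ol
Product: 33 (2E)-5-[(2R)-2-hydroxy-2,6,6-trimethylcyclohexylidene]-3-methylpenta-2,4-dien-1-ol with the (aS) allene axis (C9 on the face of the C5 hydroxyl), via bis(silyl) ether 32 (not isolated)
Conditions: IPrCuCl, chloro[1,3-bis(2,6-diisopropylphenyl)imidazol-2-ylidene]copper (5 mol %), NaOtBu (10 mol %), (EtO)2MeSiH (3 equiv), toluene, 0 °C → rt; then K2CO3, MeOH
Reagents that add atoms: none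
Why: Copper hydride-catalysed SN2' reduction of the propargylic oxirane should deliver hydride to C8 anti to the breaking C6–O bond, so the C5/C6 configuration is relayed into the allene axis while C5–O is retained.

Step 18
Reactants: 33 the allenic diol
Product: 34 (2E)-3-[(2R,7aR)-4,4,7a-trimethyl-2,4,5,6,7,7a-hexahydro-1-benzofuran-2-yl]but-2-en-1-ol
Conditions: Ph3PAuCl (2 mol %), AgBF4 (2 mol %), THF, 0 °C
Reagents that add atoms: none
Why: Gold-catalysed 5-endo cycloisomerisation of the α-hydroxyallene (anti oxyauration, then protodeauration) should transfer the axis to C8, placing the side chain trans to the C5 methyl group, that is (8R).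

Step 19
Reactants: 34 the furanoid allylic alcohol
Product: 36 {(2E)-3-[(2R,7aR)-4,4,7a-trimethyl-2,4,5,6,7,7a-hexahydro-1-benzofuran-2-yl]but-2-en-1-yl}triphenylphosphonium bromide, via allylic bromide 35 (not isolated)
Conditions: CBr4 (1.1 equiv), PPh3 (2.3 equiv), 2,6-lutidine, CH2Cl2, 0 °C; then MeCN, 40 °C
Reagents that add atoms: carbon tetrabromide, BrC(Br)(Br)Br; triphenylphosphine, c1ccc(cc1)P(c1ccccc1)c1ccccc1
Why: Appel bromination and quaternisation of triphenylphosphine under neutral conditions avoid the acid that would ionise the doubly allylic C8–O bond.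

Step 20
Reactants: 36 the furanoid C15 phosphonium bromide; 24 the C25 aldehyde
Product: 38 (5R,8R,6'R)-5,8-epoxy-5,8-dihydro-β,ε-carotene, via phosphorus ylide 37 (not isolated)
Conditions: NaOMe added slowly to 36 + 24, CH2Cl2/MeOH, 0 °C → rt; then ethyl acetate, reflux under argon (Z→E), crystallisation
Reagents that add atoms: none
Why: Wittig olefination forms C11=C12; generating the ylide in the presence of the aldehyde keeps its lifetime short, and thermal equilibration should give the all-(E) polyene without acid, so C8 is not disturbed.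

**Compound list**

1 | 4-methylpent-3-en-1-ol | CC(C)=CCCO | starting material
2 | N,N-diisopropylcarbamoyl chloride | CC(C)N(C(C)C)C(=O)Cl | starting material
3 | 4-methylpent-3-en-1-yl N,N-diisopropylcarbamate | CC(C)=CCCOC(=O)N(C(C)C)C(C)C | intermediate
4 | 4-methoxy-4-methylpentyl N,N-diisopropylcarbamate | COC(C)(C)CCCOC(=O)N(C(C)C)C(C)C | intermediate
5 | 2-[dimethyl(phenyl)silyl]-4,4,5,5-tetramethyl-1,3,2-dioxaborolane | C[Si](C)(c1ccccc1)B1OC(C)(C)C(C)(C)O1 | starting material
6 | (1R)-1-lithio-4-methoxy-4-methylpentyl N,N-diisopropylcarbamate | COC(C)(C)CC[C@H](OC(=O)N(C(C)C)C(C)C)[Li] | intermediate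
7 | lithium [(1R)-1-(diisopropylcarbamoyloxy)-4-methoxy-4-methylpentyl][dimethyl(phenyl)silyl](pinacolato)borate | [Li+].COC(C)(C)CC[C@H](OC(=O)N(C(C)C)C(C)C)[B-]1([Si](C)(C)c2ccccc2)OC(C)(C)C(C)(C)O1 | intermediate
8 | 2-[(1S)-1-[dimethyl(phenyl)silyl]-4-methoxy-4-methylpentyl]-4,4,5,5-tetramethyl-1,3,2-dioxaborolane | COC(C)(C)CC[C@@H]([Si](C)(C)c1ccccc1)B1OC(C)(C)C(C)(C)O1 | intermediate
9 | (2Z)-3-iodobut-2-en-1-ol | C/C(I)=C/CO | starting material
10 | tert-butyl{[(2Z)-3-iodobut-2-en-1-yl]oxy}diphenylsilane | C/C(I)=C/CO[Si](c1ccccc1)(c1ccccc1)C(C)(C)C | intermediate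
11 | alkenyllithium from 10 (lithium cis to CH2OSi) | C/C([Li])=C/CO[Si](c1ccccc1)(c1ccccc1)C(C)(C)C | intermediate
12 | lithium alkenyl[(1S)-1-[dimethyl(phenyl)silyl]-4-methoxy-4-methylpentyl](pinacolato)borate (boron cis to CH2OSi) | [Li+].COC(C)(C)CC[C@@H]([Si](C)(C)c1ccccc1)[B-]1(OC(C)(C)C(C)(C)O1)/C(C)=C\CO[Si](c1ccccc1)(c1ccccc1)C(C)(C)C | intermediate
13 | β-iodoalkyl boronic ester (anti adduct of iodine and the migrating group; one of the two diastereomers drawn) | COC(C)(C)CC[C@@H]([Si](C)(C)c1ccccc1)[C@@](C)(B1OC(C)(C)C(C)(C)O1)[C@@H](I)CO[Si](c1ccccc1)(c1ccccc1)C(C)(C)C | intermediate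
14 | tert-butyl{[(2E,4R)-4-[dimethyl(phenyl)silyl]-7-methoxy-3,7-dimethyloct-2-en-1-yl]oxy}diphenylsilane | COC(C)(C)CC[C@@H]([Si](C)(C)c1ccccc1)/C(C)=C/CO[Si](c1ccccc1)(c1ccccc1)C(C)(C)C | intermediate
15 | tert-butyl(diphenyl){[(1R)-2,6,6-trimethylcyclohex-2-en-1-yl]methoxy}silane | CC1=CCCC(C)(C)[C@H]1CO[Si](c1ccccc1)(c1ccccc1)C(C)(C)C | intermediate
16 | [(1R)-2,6,6-trimethylcyclohex-2-en-1-yl]methanol | CC1=CCCC(C)(C)[C@H]1CO | intermediate
17 | 1-(triphenyl-λ5-phosphanylidene)propan-2-one | CC(=O)C=P(c1ccccc1)(c1ccccc1)c1ccccc1 | starting material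
18 | (1R)-2,6,6-trimethylcyclohex-2-ene-1-carbaldehyde | CC1=CCCC(C)(C)[C@H]1C=O | intermediate
19 | (3E)-4-[(1R)-2,6,6-trimethylcyclohex-2-en-1-yl]but-3-en-2-one | CC1=CCCC(C)(C)[C@H]1/C=C/C(C)=O | intermediate
20 | (1E)-3-methyl-1-[(1R)-2,6,6-trimethylcyclohex-2-en-1-yl]penta-1,4-dien-3-ol (C3 epimers) | CC1=CCCC(C)(C)[C@H]1/C=C/C(C)(O)C=C | intermediate
21 | {(2E,4E)-3-methyl-5-[(1R)-2,6,6-trimethylcyclohex-2-en-1-yl]penta-2,4-dien-1-yl}triphenylphosphonium bromide | CC1=CCCC(C)(C)[C@H]1/C=C/C(C)=C/C[P+](c1ccccc1)(c1ccccc1)c1ccccc1.[Br-] | intermediate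
22 | (2E,4E,6E)-2,7-dimethylocta-2,4,6-trienedial | O=C/C(C)=C/C=C/C=C(\C)C=O | starting material
23 | ylide of 21 | CC1=CCCC(C)(C)[C@H]1/C=C/C(C)=C/C=P(c1ccccc1)(c1ccccc1)c1ccccc1 | intermediate
24 | (2E,4E,6E,8E,10E,12E)-2,7,11-trimethyl-13-[(1R)-2,6,6-trimethylcyclohex-2-en-1-yl]trideca-2,4,6,8,10,12-hexaenal | CC1=CCCC(C)(C)[C@H]1/C=C/C(C)=C/C=C/C(C)=C/C=C/C=C(C)/C=O | intermediate
25 | 2,6,6-trimethylcyclohex-1-ene-1-carbaldehyde | CC1=C(C=O)C(C)(C)CCC1 | starting material
26 | (2,6,6-trimethylcyclohex-1-en-1-yl)methanol | CC1=C(CO)C(C)(C)CCC1 | intermediate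
27 | [(1R,6R)-2,2,6-trimethyl-7-oxabicyclo[4.1.0]heptan-1-yl]methanol | CC1(C)CCC[C@@]2(C)O[C@@]12CO | intermediate
28 | (1S,6R)-2,2,6-trimethyl-7-oxabicyclo[4.1.0]heptane-1-carbaldehyde | CC1(C)CCC[C@@]2(C)O[C@@]12C=O | intermediate
29 | (1R,6R)-1-ethynyl-2,2,6-trimethyl-7-oxabicyclo[4.1.0]heptane | CC1(C)CCC[C@@]2(C)O[C@@]12C#C | intermediate
30 | (2E)-3-iodobut-2-en-1-ol | C/C(I)=C\CO | starting material
31 | (2E)-3-methyl-5-[(1R,6R)-2,2,6-trimethyl-7-oxabicyclo[4.1.0]heptan-1-yl]pent-2-en-4-yn-1-ol | CC1(C)CCC[C@@]2(C)O[C@@]12C#C/C(C)=C/CO | intermediate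
32 | bis[diethoxy(methyl)silyl] ether of 33 | CC1(C)CCC[C@@](C)(O[Si](C)(OCC)OCC)C1=[C@@]=C([H])/C(C)=C/CO[Si](C)(OCC)OCC | intermediate
33 | (2E)-5-[(2R)-2-hydroxy-2,6,6-trimethylcyclohexylidene]-3-methylpenta-2,4-dien-1-ol, (aS) axis | CC1(C)CCC[C@@](C)(O)C1=[C@@]=C([H])/C(C)=C/CO | intermediate
34 | (2E)-3-[(2R,7aR)-4,4,7a-trimethyl-2,4,5,6,7,7a-hexahydro-1-benzofuran-2-yl]but-2-en-1-ol | OC/C=C(\C)[C@H]1C=C2C(C)(C)CCC[C@@]2(C)O1 | intermediate
35 | (2R,7aR)-2-[(2E)-4-bromobut-2-en-2-yl]-4,4,7a-trimethyl-2,4,5,6,7,7a-hexahydro-1-benzofuran | BrC/C=C(\C)[C@H]1C=C2C(C)(C)CCC[C@@]2(C)O1 | intermediate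
36 | {(2E)-3-[(2R,7aR)-4,4,7a-trimethyl-2,4,5,6,7,7a-hexahydro-1-benzofuran-2-yl]but-2-en-1-yl}triphenylphosphonium bromide | [Br-].C(/C=C(\C)[C@H]1C=C2C(C)(C)CCC[C@@]2(C)O1)[P+](c1ccccc1)(c1ccccc1)c1ccccc1 | intermediate
37 | ylide of 36 | C(/C=C(\C)[C@H]1C=C2C(C)(C)CCC[C@@]2(C)O1)=P(c1ccccc1)(c1ccccc1)c1ccccc1 | intermediate
38 | (5R,8R,6'R)-5,8-epoxy-5,8-dihydro-β,ε-carotene | CC1=CCCC(C)(C)[C@H]1/C=C/C(C)=C/C=C/C(C)=C/C=C/C=C(C)/C=C/C=C(\C)[C@H]1C=C2C(C)(C)CCC[C@@]2(C)O1 | target

**Count**

Total: 20 steps. Longest linear sequence: 11 steps (1, 2, 3, 5, 6, 7, 8, 9, 10, 11, 20).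

**Steps most likely to fail**

Step 6. The tertiary cation may lose a proton, or the allylic silyl ether may ionise with 1,4-elimination of silicon, before ring closure; a syn pathway may also erode the chirality transfer. The fallback uses known chemistry, sets out from ylide 17 and returns at (R)-α-ionone 19. Wittig reaction of 17 with commercial citral would give pseudoionone F1. Treatment with 85% H3PO4 would close the same C1'–C6' bond by the classical proton-initiated cyclisation to racemic α-ionone F2. Preparative chromatography of F2 on a chiral stationary phase (cellulose carbamate type) would deliver 19, which re-enters at step 9.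

Step 17. Hydride may be delivered on the face of the epoxide oxygen (syn mode through an oxygen-bound metal hydride), which would lead to the C8 epimer, or the alkene may be over-reduced. The fallback sets out from epoxy aldehyde 28 and returns at alcohol 34. Horner–Wadsworth–Emmons reaction of 28 with triethyl 3-methyl-4-phosphonocrotonate (NaH, THF) would give ethyl (2E,4E)-3-methyl-5-[(1S,6R)-2,2,6-trimethyl-7-oxabicyclo[4.1.0]heptan-1-yl]penta-2,4-dienoate F3. A trace of HCl in CHCl3 would trigger the known epoxide-to-furanoid rearrangement (C5–O retained) to the C8 epimer pair, from which ethyl (2E)-3-[(2R,7aR)-4,4,7a-trimethyl-2,4,5,6,7,7a-hexahydro-1-benzofuran-2-yl]but-2-enoate F4 would be separated by chromatography. Reduction of F4 with i-Bu2AlH would give 34.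

Step 18. The Lewis-acidic metal may ionise the doubly allylic C8–O bond of the product (epimerisation at C8), or the vinylallene may enter a Nazarov-type closure. The fallback sets out from allenic diol 33 and returns at 34. Iodocyclisation (N-iodosuccinimide, NaHCO3, CH2Cl2, 0 °C), with the tertiary hydroxyl attacking anti to the iodonium in the same axis-to-centre sense, would give (2E)-3-[(2S,7aR)-3-iodo-4,4,7a-trimethyl-2,4,5,6,7,7a-hexahydro-1-benzofuran-2-yl]but-2-en-1-ol F5. Hydrodeiodination of F5 (Bu3SnH, Pd(PPh3)4 cat., THF) would give 34.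

**Further compounds**

F1 | step 6 | (3E,5E)-6,10-dimethylundeca-3,5,9-trien-2-one (pseudoionone; 5Z isomer also present) | CC(C)=CCC/C(C)=C/C=C/C(C)=O
F2 | step 6 | racemic (3E)-4-(2,6,6-trimethylcyclohex-2-en-1-yl)but-3-en-2-one | CC1=CCCC(C)(C)C1/C=C/C(C)=O
F3 | step 17 | ethyl (2E,4E)-3-methyl-5-[(1S,6R)-2,2,6-trimethyl-7-oxabicyclo[4.1.0]heptan-1-yl]penta-2,4-dienoate | CC1(C)CCC[C@@]2(C)O[C@@]12/C=C/C(C)=C/C(=O)OCC
F4 | step 17 | ethyl (2E)-3-[(2R,7aR)-4,4,7a-trimethyl-2,4,5,6,7,7a-hexahydro-1-benzofuran-2-yl]but-2-enoate | CCOC(=O)/C=C(\C)[C@H]1C=C2C(C)(C)CCC[C@@]2(C)O1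
F5 | step 18 | (2E)-3-[(2S,7aR)-3-iodo-4,4,7a-trimethyl-2,4,5,6,7,7a-hexahydro-1-benzofuran-2-yl]but-2-en-1-ol | OC/C=C(\C)[C@H]1C(I)=C2C(C)(C)CCC[C@@]2(C)O1
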